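The route rests on unzipping both rings at C4–C5 and C9–C10 to an acyclic (2R,3S)-epoxy triene whose C8=C9 alkene bears a CH2SiMe3 group. With MeAlCl2 the oxirane opens at C4, the C5=C10 alkene closes ring A, and the allylsilane then closes ring B through C9–C10, the last ring formed, setting C4, C5, C10 and C9 and unveiling the exocyclic C8=C17 alkene in one operation. The step exploits the C8=C17 methylene flanking C9 in ring B, the imprint of an allylsilane terminator, and the C3 oxygen beside quaternary C4 in ring A, the imprint of an epoxide initiator.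

Key step: step 14

Remark on naming: the bicyclic compounds carry labdane numbers (ring A = C1–C5 and C10; ring B = C5–C10; C17 = methylene carbon on C8; C18 = 4α-methyl; C19 = 4β carbon; C20 = 10β-methyl; C11–C16 = side chain on C9). The same numbers are used for the corresponding carbons of the open-chain precursors in the Why lines. In this notation the target is 3α-acetoxy-15-hydroxylabda-8(17),13E-dien-19-oic acid of the normal series (5α-H, 9α-H, 10β-CH3).

Step 1
Reactants: 1 geraniol [(2E)-3,7-dimethylocta-2,6-dien-1-ol]; 2 tert-butyl(chloro)diphenylsilane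
Product: 3 tert-butyl{[(2E)-3,7-dimethylocta-2,6-dien-1-yl]oxy}diphenylsilane
Conditions: imidazole, CH2Cl2, 0 °C to rt
Reagents that add atoms: tert-butyl(chloro)diphenylsilane, CC(C)(C)[Si](Cl)(c1ccccc1)c1ccccc1
Why: Imidazole-promoted O-silylation of the primary allylic alcohol (silyl ether protection) installs a group that withstands the Grignard, hydride, Claisen and Lewis acid steps and is removed only at the end.

Step 2
Reactants: 3 tert-butyl{[(2E)-3,7-dimethylocta-2,6-dien-1-yl]oxy}diphenylsilane; 4 3-chloroperoxybenzoic acid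
Product: 5 tert-butyl{[(2E)-5-(3,3-dimethyloxiran-2-yl)-3-methylpent-2-en-1-yl]oxy}diphenylsilane (racemic)
Conditions: mCPBA, NaHCO3, CH2Cl2, −20 to 0 °C
Reagents that add atoms: 3-chloroperoxybenzoic acid, OOC(=O)c1cccc(Cl)c1
Why: Prilezhaev epoxidation occurs at the remote, more electron-rich trisubstituted alkene, the 2,3-alkene being deactivated by the allylic oxygen and screened by the bulky silyl group; the new stereocentre is lost in step 3.

Step 3
Reactants: 5 tert-butyl{[(2E)-5-(3,3-dimethyloxiran-2-yl)-3-methylpent-2-en-1-yl]oxy}diphenylsilane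
Product: 6 (4E)-6-(tert-butyldiphenylsilyloxy)-4-methylhex-4-enal
Conditions: H5IO6, THF/Et2O, 0 °C
Reagents that add atoms: none
Why: Periodic acid hydrolyses the oxirane to the glycol and cleaves it (Malaprade cleavage), releasing acetone and the aldehyde without touching the allylic silyl ether.

Step 4
Reactants: 6 (4E)-6-(tert-butyldiphenylsilyloxy)-4-methylhex-4-enal; 7 (2-bromoallyl)trimethylsilane
Product: 9 (6E)-8-(tert-butyldiphenylsilyloxy)-6-methyl-2-[(trimethylsilyl)methyl]octa-1,6-dien-3-ol (racemic), via Grignard reagent 8 (not isolated)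
Conditions: Mg, THF, rt; then 6, THF, −78 to 0 °C; aq. NH4Cl
Reagents that add atoms: (2-bromoallyl)trimethylsilane, C=C(Br)C[Si](C)(C)C
Why: 1,2-Addition of the vinyl Grignard reagent to the aldehyde (Grignard reaction) gives the 2-(silylmethyl)allylic alcohol; the carbinol centre is formed racemic and is erased in step 5.

Step 5
Reactants: 9 (6E)-8-(tert-butyldiphenylsilyloxy)-6-methyl-2-[(trimethylsilyl)methyl]octa-1,6-dien-3-ol; 10 triethyl orthoacetate
Product: 12 ethyl (4Z,8E)-10-(tert-butyldiphenylsilyloxy)-8-methyl-4-[(trimethylsilyl)methyl]deca-4,8-dienoate, via ketene acetal 11 (not isolated)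
Conditions: MeC(OEt)3 (excess), EtCO2H (cat.), 135–140 °C, removal of EtOH
Reagents that add atoms: triethyl orthoacetate, CCOC(C)(OCC)OCC
Why: Johnson–Claisen [3,3]-sigmatropic rearrangement of the ketene acetal through a chair with the C9 substituent equatorial delivers the trisubstituted C8=C9 alkene with C7 trans to C11 and adds C6 and C5; the weak carboxylic acid catalyst should leave the allylsilane intact.

Step 6
Reactants: 12 ethyl (4Z,8E)-10-(tert-butyldiphenylsilyloxy)-8-methyl-4-[(trimethylsilyl)methyl]deca-4,8-dienoate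
Product: 13 (4Z,8E)-10-(tert-butyldiphenylsilyloxy)-8-methyl-4-[(trimethylsilyl)methyl]deca-4,8-dienal
Conditions: i-Bu2AlH (1.05 equiv), CH2Cl2, −78 °C; aq. potassium sodium tartrate
Reagents that add atoms: none
Why: Partial reduction of the ester with one equivalent of i-Bu2AlH at −78 °C stops at the tetrahedral aluminium hemiacetal, which gives the aldehyde on work-up.

Step 7
Reactants: 13 (4Z,8E)-10-(tert-butyldiphenylsilyloxy)-8-methyl-4-[(trimethylsilyl)methyl]deca-4,8-dienal; 14 isopropenylmagnesium bromide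
Product: 15 (6Z,10E)-12-(tert-butyldiphenylsilyloxy)-2,10-dimethyl-6-[(trimethylsilyl)methyl]dodeca-1,6,10-trien-3-ol (racemic)
Conditions: THF, −78 to 0 °C; aq. NH4Cl
Reagents that add atoms: isopropenylmagnesium bromide, C=C(C)[Mg]Br
Why: Grignard addition of the isopropenyl nucleophile to the aldehyde sets up the second 2-substituted allylic alcohol; its racemic carbinol centre is erased in step 8.

Step 8
Reactants: 15 (6Z,10E)-12-(tert-butyldiphenylsilyloxy)-2,10-dimethyl-6-[(trimethylsilyl)methyl]dodeca-1,6,10-trien-3-ol; 10 triethyl orthoacetate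
Product: 17 ethyl (4E,8Z,12E)-14-(tert-butyldiphenylsilyloxy)-4,12-dimethyl-8-[(trimethylsilyl)methyl]tetradeca-4,8,12-trienoate, via ketene acetal 16 (not isolated)
Conditions: MeC(OEt)3 (excess), EtCO2H (cat.), 135–140 °C, removal of EtOH
Reagents that add atoms: triethyl orthoacetate, CCOC(C)(OCC)OCC
Why: A second Johnson–Claisen rearrangement through a chair with the chain equatorial forms the E-trisubstituted C5=C10 alkene and adds C2 and C3.

Step 9
Reactants: 17 ethyl (4E,8Z,12E)-14-(tert-butyldiphenylsilyloxy)-4,12-dimethyl-8-[(trimethylsilyl)methyl]tetradeca-4,8,12-trienoate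
Product: 18 (4E,8Z,12E)-14-(tert-butyldiphenylsilyloxy)-4,12-dimethyl-8-[(trimethylsilyl)methyl]tetradeca-4,8,12-trienal
Conditions: i-Bu2AlH (1.05 equiv), CH2Cl2, −78 °C; aq. potassium sodium tartrate
Reagents that add atoms: none
Why: Partial ester reduction by i-Bu2AlH at −78 °C again stops at the aluminium hemiacetal and gives the C3 aldehyde on work-up.

Step 10
Reactants: 18 (4E,8Z,12E)-14-(tert-butyldiphenylsilyloxy)-4,12-dimethyl-8-[(trimethylsilyl)methyl]tetradeca-4,8,12-trienal; 19 methyl 2-[bis(2,2,2-trifluoroethoxy)phosphoryl]propanoate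
Product: 21 methyl (2Z,6E,10Z,14E)-16-(tert-butyldiphenylsilyloxy)-2,6,14-trimethyl-10-[(trimethylsilyl)methyl]hexadeca-2,6,10,14-tetraenoate, via phosphonate carbanion 20 (not isolated)
Conditions: KN(SiMe3)2, 18-crown-6, THF, −78 °C
Reagents that add atoms: methyl 2-[bis(2,2,2-trifluoroethoxy)phosphoryl]propanoate, COC(=O)C(C)P(=O)(OCC(F)(F)F)OCC(F)(F)F
Why: Still–Gennari modification of the Horner–Wadsworth–Emmons reaction: the electron-poor bis(trifluoroethyl) phosphonate with a dissociated potassium counter-ion eliminates under kinetic control to the Z-enoate, which places the future C19 carbon cis to the chain.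

Step 11
Reactants: 21 methyl (2Z,6E,10Z,14E)-16-(tert-butyldiphenylsilyloxy)-2,6,14-trimethyl-10-[(trimethylsilyl)methyl]hexadeca-2,6,10,14-tetraenoate
Product: 22 (2Z,6E,10Z,14E)-16-(tert-butyldiphenylsilyloxy)-2,6,14-trimethyl-10-[(trimethylsilyl)methyl]hexadeca-2,6,10,14-tetraen-1-ol
Conditions: i-Bu2AlH (2.5 equiv), CH2Cl2, −78 to 0 °C; aq. potassium sodium tartrate
Reagents that add atoms: none
Why: 1,2-Reduction of the unsaturated ester by i-Bu2AlH gives the Z-allylic alcohol required as the handle for the directed epoxidation.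

Step 12
Reactants: 22 (2Z,6E,10Z,14E)-16-(tert-butyldiphenylsilyloxy)-2,6,14-trimethyl-10-[(trimethylsilyl)methyl]hexadeca-2,6,10,14-tetraen-1-ol; 23 tert-butyl hydroperoxide
Product: 24 {(2R,3S)-3-[(3E,7Z,11E)-13-(tert-butyldiphenylsilyloxy)-3,11-dimethyl-7-[(trimethylsilyl)methyl]trideca-3,7,11-trien-1-yl]-2-methyloxiran-2-yl}methanol
Conditions: Ti(OiPr)4 (cat.), D-(−)-diethyl tartrate (cat.), t-BuOOH, 4 Å molecular sieves, CH2Cl2, −20 °C
Reagents that add atoms: tert-butyl hydroperoxide, CC(C)(C)OO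
Why: Katsuki–Sharpless asymmetric epoxidation is confined to the allylic alcohol alkene, and the D-(−)-tartrate ligand directs oxygen to the face that gives the (2R,3S)-oxirane, which fixes C3 as (S) and stores the configuration later relayed to C4; the allylsilane and the other alkenes are not touched.

Step 13
Reactants: 24 {(2R,3S)-3-[(3E,7Z,11E)-13-(tert-butyldiphenylsilyloxy)-3,11-dimethyl-7-[(trimethylsilyl)methyl]trideca-3,7,11-trien-1-yl]-2-methyloxiran-2-yl}methanol; 25 tert-butyl(chloro)dimethylsilane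
Product: 26 tert-butyl({(2R,3S)-3-[(3E,7Z,11E)-13-(tert-butyldiphenylsilyloxy)-3,11-dimethyl-7-[(trimethylsilyl)methyl]trideca-3,7,11-trien-1-yl]-2-methyloxiran-2-yl}methoxy)dimethylsilane
Conditions: imidazole, DMF, 0 °C to rt
Reagents that add atoms: tert-butyl(chloro)dimethylsilane, CC(C)(C)[Si](C)(C)Cl
Why: Silylation of the primary hydroxyl gives a bulky, poorly coordinating ether that should neither chelate the Lewis acid nor attack the C4 cation in the key step.

Step 14
Reactants: 26 tert-butyl({(2R,3S)-3-[(3E,7Z,11E)-13-(tert-butyldiphenylsilyloxy)-3,11-dimethyl-7-[(trimethylsilyl)methyl]trideca-3,7,11-trien-1-yl]-2-methyloxiran-2-yl}methoxy)dimethylsilane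
Product: 27 19-(tert-butyldimethylsilyloxy)-15-(tert-butyldiphenylsilyloxy)labda-8(17),13E-dien-3β-ol
Conditions: MeAlCl2 (2.5 equiv), CH2Cl2, −78 °C; then Et3N, MeOH, aq. NaHCO3
Reagents that add atoms: none
Why: MeAlCl2 coordinates the oxirane oxygen and ionises the C4–O bond at the more substituted carbon; the C5=C10 alkene attacks C4 anti to the departing oxygen, the resulting C10 cation is captured by C9 of the allylsilane, and the β-silyl cation at C8 loses the silyl group to leave the C8=C17 methylene, the closest known type being Lewis acid epoxy-polyene cyclisation terminated by SE2′ attack of an allylsilane. Ring A closes first by a 6-endo opening of the oxirane (both oxirane carbons end in the ring) that is 6-endo-trig at C5=C10, and ring B closes last by a 6-endo-trig attack of C8=C9 on C10. C3 keeps the (S) configuration set in step 12 with its oxygen equatorial (3β), and C4 is inverted stereospecifically, so the silyloxymethyl group that was cis to the chain on the oxirane becomes axial (4β, C19) and the methyl equatorial. The E geometry of C5=C10 in a chair–chair array gives the trans ring fusion (5α-H, 10β-CH3), and the geometry of C8=C9 (C7 trans to C11) places the side chain at C9 equatorial (9β). The step needs opening at C4 and not at C3 (secured by the tertiary centre), termination at the bicyclic stage (secured because desilylation outruns attack by the remote C13=C14 alkene) and a regiodefined exocyclic alkene (secured by the position of silicon); the inductive pull of the silyloxymethyl group slows ionisation, which is why a strong, non-chelating Lewis acid at low temperature is chosen.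

Step 15
Reactants: 27 19-(tert-butyldimethylsilyloxy)-15-(tert-butyldiphenylsilyloxy)labda-8(17),13E-dien-3β-ol
Product: 28 19-(tert-butyldimethylsilyloxy)-15-(tert-butyldiphenylsilyloxy)labda-8(17),13E-dien-3-one
Conditions: Dess–Martin periodinane, NaHCO3, CH2Cl2, rt
Reagents that add atoms: none
Why: Dess–Martin oxidation of the secondary alcohol under buffered, neutral conditions gives the C3 ketone without migration of the exocyclic alkene or loss of silyl groups.

Step 16
Reactants: 28 19-(tert-butyldimethylsilyloxy)-15-(tert-butyldiphenylsilyloxy)labda-8(17),13E-dien-3-one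
Product: 29 19-(tert-butyldimethylsilyloxy)-15-(tert-butyldiphenylsilyloxy)labda-8(17),13E-dien-3α-ol
Conditions: LiBH(s-Bu)3, THF, −78 °C; then H2O
Reagents that add atoms: none
Why: The bulky tri-sec-butylborohydride attacks the C3 ketone along the equatorial trajectory because the axial approach is blocked by the axial hydrogens at C1 and C5, giving the axial 3α-alcohol (sterically controlled ketone reduction).

Step 17
Reactants: 29 19-(tert-butyldimethylsilyloxy)-15-(tert-butyldiphenylsilyloxy)labda-8(17),13E-dien-3α-ol; 30 acetic anhydride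
Product: 31 3α-acetoxy-19-(tert-butyldimethylsilyloxy)-15-(tert-butyldiphenylsilyloxy)labda-8(17),13E-diene
Conditions: Ac2O, DMAP, pyridine, 40 °C
Reagents that add atoms: acetic anhydride, CC(=O)OC(C)=O
Why: DMAP-catalysed acyl transfer (Steglich-type acylation) acetylates the hindered axial hydroxyl.

Step 18
Reactants: 31 3α-acetoxy-19-(tert-butyldimethylsilyloxy)-15-(tert-butyldiphenylsilyloxy)labda-8(17),13E-diene
Product: 32 3α-acetoxy-15-(tert-butyldiphenylsilyloxy)labda-8(17),13E-dien-19-ol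
Conditions: camphorsulfonic acid (cat.), MeOH/CH2Cl2, 0 °C to rt
Reagents that add atoms: none
Why: Acid-catalysed methanolysis cleaves the alkyl tert-butyldimethylsilyl ether far faster than the tert-butyldiphenylsilyl ether, and the acetate cannot migrate because O3 and C19 are trans-diaxial (selective desilylation).

Step 19
Reactants: 32 3α-acetoxy-15-(tert-butyldiphenylsilyloxy)labda-8(17),13E-dien-19-ol
Product: 33 3α-acetoxy-15-(tert-butyldiphenylsilyloxy)labda-8(17),13E-dien-19-al
Conditions: Dess–Martin periodinane, NaHCO3, CH2Cl2, rt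
Reagents that add atoms: none
Why: Dess–Martin oxidation of the neopentyl primary alcohol gives the aldehyde, which has no α-hydrogen and so cannot epimerise.

Step 20
Reactants: 33 3α-acetoxy-15-(tert-butyldiphenylsilyloxy)labda-8(17),13E-dien-19-al; 34 sodium chlorite
Product: 35 3α-acetoxy-15-(tert-butyldiphenylsilyloxy)labda-8(17),13E-dien-19-oic acid
Conditions: NaClO2, NaH2PO4, 2-methyl-2-butene, t-BuOH/H2O, rt
Reagents that add atoms: sodium chlorite, [Na+].[O-]Cl=O
Why: Pinnick (Lindgren) oxidation by chlorous acid converts the hindered aldehyde to the acid while 2-methyl-2-butene scavenges hypochlorous acid and protects the two alkenes.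

Step 21
Reactants: 35 3α-acetoxy-15-(tert-butyldiphenylsilyloxy)labda-8(17),13E-dien-19-oic acid
Product: 36 3α-acetoxy-15-hydroxylabda-8(17),13E-dien-19-oic acid [(1R,2R,4aR,5S,8aR)-2-acetoxy-5-[(3E)-5-hydroxy-3-methylpent-3-en-1-yl]-1,4a-dimethyl-6-methylidenedecahydronaphthalene-1-carboxylic acid]
Conditions: Bu4NF, AcOH, THF, rt
Reagents that add atoms: none
Why: Fluoride-induced cleavage of the silyl ether, buffered with acetic acid so that the hindered acetate survives, frees the C15 allylic alcohol and gives the target.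

Compound list
1 | geraniol, (2E)-3,7-dimethylocta-2,6-dien-1-ol | CC(C)=CCC/C(C)=C/CO | starting material
2 | tert-butyl(chloro)diphenylsilane | CC(C)(C)[Si](Cl)(c1ccccc1)c1ccccc1 | starting material
3 | tert-butyl{[(2E)-3,7-dimethylocta-2,6-dien-1-yl]oxy}diphenylsilane | CC(C)=CCC/C(C)=C/CO[Si](c1ccccc1)(c1ccccc1)C(C)(C)C | intermediate
4 | 3-chloroperoxybenzoic acid | OOC(=O)c1cccc(Cl)c1 | starting material
5 | tert-butyl{[(2E)-5-(3,3-dimethyloxiran-2-yl)-3-methylpent-2-en-1-yl]oxy}diphenylsilane (racemic) | CC1(C)OC1CC/C(C)=C/CO[Si](c1ccccc1)(c1ccccc1)C(C)(C)C | intermediate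
6 | (4E)-6-(tert-butyldiphenylsilyloxy)-4-methylhex-4-enal | O=CCC/C(C)=C/CO[Si](c1ccccc1)(c1ccccc1)C(C)(C)C | intermediate
7 | (2-bromoallyl)trimethylsilane | C=C(Br)C[Si](C)(C)C | starting material
8 | [3-(trimethylsilyl)prop-1-en-2-yl]magnesium bromide | C=C([Mg]Br)C[Si](C)(C)C | intermediate (not isolated)
9 | (6E)-8-(tert-butyldiphenylsilyloxy)-6-methyl-2-[(trimethylsilyl)methyl]octa-1,6-dien-3-ol (racemic) | C=C(C[Si](C)(C)C)C(O)CC/C(C)=C/CO[Si](c1ccccc1)(c1ccccc1)C(C)(C)C | intermediate
10 | triethyl orthoacetate (1,1,1-triethoxyethane) | CCOC(C)(OCC)OCC | starting material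
11 | 1-ethoxyvinyl ether (ketene acetal) of 9 | C=C(OCC)OC(CC/C(C)=C/CO[Si](c1ccccc1)(c1ccccc1)C(C)(C)C)C(=C)C[Si](C)(C)C | intermediate (not isolated)
12 | ethyl (4Z,8E)-10-(tert-butyldiphenylsilyloxy)-8-methyl-4-[(trimethylsilyl)methyl]deca-4,8-dienoate | CCOC(=O)CC/C(C[Si](C)(C)C)=C/CC/C(C)=C/CO[Si](c1ccccc1)(c1ccccc1)C(C)(C)C | intermediate
13 | (4Z,8E)-10-(tert-butyldiphenylsilyloxy)-8-methyl-4-[(trimethylsilyl)methyl]deca-4,8-dienal | O=CCC/C(C[Si](C)(C)C)=C/CC/C(C)=C/CO[Si](c1ccccc1)(c1ccccc1)C(C)(C)C | intermediate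
14 | isopropenylmagnesium bromide | C=C(C)[Mg]Br | starting material
15 | (6Z,10E)-12-(tert-butyldiphenylsilyloxy)-2,10-dimethyl-6-[(trimethylsilyl)methyl]dodeca-1,6,10-trien-3-ol (racemic) | C=C(C)C(O)CC/C(C[Si](C)(C)C)=C/CC/C(C)=C/CO[Si](c1ccccc1)(c1ccccc1)C(C)(C)C | intermediate
16 | 1-ethoxyvinyl ether (ketene acetal) of 15 | C=C(OCC)OC(CC/C(C[Si](C)(C)C)=C/CC/C(C)=C/CO[Si](c1ccccc1)(c1ccccc1)C(C)(C)C)C(C)=C | intermediate (not isolated)
17 | ethyl (4E,8Z,12E)-14-(tert-butyldiphenylsilyloxy)-4,12-dimethyl-8-[(trimethylsilyl)methyl]tetradeca-4,8,12-trienoate | CCOC(=O)CC/C(C)=C/CC/C(C[Si](C)(C)C)=C/CC/C(C)=C/CO[Si](c1ccccc1)(c1ccccc1)C(C)(C)C | intermediate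
18 | (4E,8Z,12E)-14-(tert-butyldiphenylsilyloxy)-4,12-dimethyl-8-[(trimethylsilyl)methyl]tetradeca-4,8,12-trienal | O=CCC/C(C)=C/CC/C(C[Si](C)(C)C)=C/CC/C(C)=C/CO[Si](c1ccccc1)(c1ccccc1)C(C)(C)C | intermediate
19 | methyl 2-[bis(2,2,2-trifluoroethoxy)phosphoryl]propanoate | COC(=O)C(C)P(=O)(OCC(F)(F)F)OCC(F)(F)F | starting material
20 | potassium salt of the carbanion of 19 | [K+].COC(=O)[C-](C)P(=O)(OCC(F)(F)F)OCC(F)(F)F | intermediate (not isolated)
21 | methyl (2Z,6E,10Z,14E)-16-(tert-butyldiphenylsilyloxy)-2,6,14-trimethyl-10-[(trimethylsilyl)methyl]hexadeca-2,6,10,14-tetraenoate | COC(=O)/C(C)=C\CC/C(C)=C/CC/C(C[Si](C)(C)C)=C/CC/C(C)=C/CO[Si](c1ccccc1)(c1ccccc1)C(C)(C)C | intermediate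
22 | (2Z,6E,10Z,14E)-16-(tert-butyldiphenylsilyloxy)-2,6,14-trimethyl-10-[(trimethylsilyl)methyl]hexadeca-2,6,10,14-tetraen-1-ol | OC/C(C)=C\CC/C(C)=C/CC/C(C[Si](C)(C)C)=C/CC/C(C)=C/CO[Si](c1ccccc1)(c1ccccc1)C(C)(C)C | intermediate
23 | tert-butyl hydroperoxide | CC(C)(C)OO | starting material
24 | {(2R,3S)-3-[(3E,7Z,11E)-13-(tert-butyldiphenylsilyloxy)-3,11-dimethyl-7-[(trimethylsilyl)methyl]trideca-3,7,11-trien-1-yl]-2-methyloxiran-2-yl}methanol | OC[C@@]1(C)O[C@H]1CC/C(C)=C/CC/C(C[Si](C)(C)C)=C/CC/C(C)=C/CO[Si](c1ccccc1)(c1ccccc1)C(C)(C)C | intermediate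
25 | tert-butyl(chloro)dimethylsilane | CC(C)(C)[Si](C)(C)Cl | starting material
26 | tert-butyl({(2R,3S)-3-[(3E,7Z,11E)-13-(tert-butyldiphenylsilyloxy)-3,11-dimethyl-7-[(trimethylsilyl)methyl]trideca-3,7,11-trien-1-yl]-2-methyloxiran-2-yl}methoxy)dimethylsilane | CC(C)(C)[Si](C)(C)OC[C@@]1(C)O[C@H]1CC/C(C)=C/CC/C(C[Si](C)(C)C)=C/CC/C(C)=C/CO[Si](c1ccccc1)(c1ccccc1)C(C)(C)C | intermediate
27 | 19-(tert-butyldimethylsilyloxy)-15-(tert-butyldiphenylsilyloxy)labda-8(17),13E-dien-3β-ol | C=C1CC[C@@H]2[C@](C)(CC[C@H](O)[C@]2(C)CO[Si](C)(C)C(C)(C)C)[C@H]1CC/C(C)=C/CO[Si](c1ccccc1)(c1ccccc1)C(C)(C)C | intermediate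
28 | 19-(tert-butyldimethylsilyloxy)-15-(tert-butyldiphenylsilyloxy)labda-8(17),13E-dien-3-one | C=C1CC[C@@H]2[C@](C)(CCC(=O)[C@]2(C)CO[Si](C)(C)C(C)(C)C)[C@H]1CC/C(C)=C/CO[Si](c1ccccc1)(c1ccccc1)C(C)(C)C | intermediate
29 | 19-(tert-butyldimethylsilyloxy)-15-(tert-butyldiphenylsilyloxy)labda-8(17),13E-dien-3α-ol | C=C1CC[C@@H]2[C@](C)(CC[C@@H](O)[C@]2(C)CO[Si](C)(C)C(C)(C)C)[C@H]1CC/C(C)=C/CO[Si](c1ccccc1)(c1ccccc1)C(C)(C)C | intermediate
30 | acetic anhydride | CC(=O)OC(C)=O | starting material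
31 | 3α-acetoxy-19-(tert-butyldimethylsilyloxy)-15-(tert-butyldiphenylsilyloxy)labda-8(17),13E-diene | C=C1CC[C@@H]2[C@](C)(CC[C@@H](OC(C)=O)[C@]2(C)CO[Si](C)(C)C(C)(C)C)[C@H]1CC/C(C)=C/CO[Si](c1ccccc1)(c1ccccc1)C(C)(C)C | intermediate
32 | 3α-acetoxy-15-(tert-butyldiphenylsilyloxy)labda-8(17),13E-dien-19-ol | C=C1CC[C@@H]2[C@](C)(CC[C@@H](OC(C)=O)[C@]2(C)CO)[C@H]1CC/C(C)=C/CO[Si](c1ccccc1)(c1ccccc1)C(C)(C)C | intermediate
33 | 3α-acetoxy-15-(tert-butyldiphenylsilyloxy)labda-8(17),13E-dien-19-al | C=C1CC[C@@H]2[C@](C)(CC[C@@H](OC(C)=O)[C@]2(C)C=O)[C@H]1CC/C(C)=C/CO[Si](c1ccccc1)(c1ccccc1)C(C)(C)C | intermediate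
34 | sodium chlorite | [Na+].[O-]Cl=O | starting material
35 | 3α-acetoxy-15-(tert-butyldiphenylsilyloxy)labda-8(17),13E-dien-19-oic acid | C=C1CC[C@@H]2[C@](C)(CC[C@@H](OC(C)=O)[C@]2(C)C(=O)O)[C@H]1CC/C(C)=C/CO[Si](c1ccccc1)(c1ccccc1)C(C)(C)C | intermediate
36 | 3α-acetoxy-15-hydroxylabda-8(17),13E-dien-19-oic acid, (1R,2R,4aR,5S,8aR)-2-acetoxy-5-[(3E)-5-hydroxy-3-methylpent-3-en-1-yl]-1,4a-dimethyl-6-methylidenedecahydronaphthalene-1-carboxylic acid | C=C1CC[C@@H]2[C@](C)(CC[C@@H](OC(C)=O)[C@]2(C)C(=O)O)[C@H]1CC/C(C)=C/CO | target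

Total step count: 21
Longest linear sequence: 21 steps (1 to 36)

Steps most likely to fail

Step 14. What may go wrong: the electron-withdrawing silyloxymethyl group slows ionisation at C4, so Lewis acid rearrangement of the oxirane to a carbonyl compound, protodesilylation of the allylsilane or arrest after closure of ring A can outrun the cascade. The fallback replaces cationic by oxidative radical initiation, sets out from 13 and comes back at 27. Wittig reaction of 13 with ethyl 2-(triphenylphosphoranylidene)propanoate gives ethyl (2E,6Z,10E)-12-(tert-butyldiphenylsilyloxy)-2,10-dimethyl-6-[(trimethylsilyl)methyl]dodeca-2,6,10-trienoate F1. Reduction with i-Bu2AlH gives (2E,6Z,10E)-12-(tert-butyldiphenylsilyloxy)-2,10-dimethyl-6-[(trimethylsilyl)methyl]dodeca-2,6,10-trien-1-ol F2. MsCl/Et3N followed by LiBr gives tert-butyl{[(2E,6Z,10E)-12-bromo-3,11-dimethyl-7-[(trimethylsilyl)methyl]dodeca-2,6,10-trien-1-yl]oxy}diphenylsilane F3. The chiral ester (1R,2S,5R)-5-methyl-2-(2-phenylpropan-2-yl)cyclohexyl 2-methyl-3-oxobutanoate F4 is made from (−)-8-phenylmenthol and ethyl 2-methyl-3-oxobutanoate (DMAP, toluene, reflux). Its dianion (NaH, then n-BuLi, THF, 0 °C) is alkylated at the terminal carbon with F3 to give (1R,2S,5R)-5-methyl-2-(2-phenylpropan-2-yl)cyclohexyl (6E,10Z,14E)-16-(tert-butyldiphenylsilyloxy)-2,6,14-trimethyl-3-oxo-10-[(trimethylsilyl)methyl]hexadeca-6,10,14-trienoate F5. Mn(OAc)3 and Cu(OAc)2 in AcOH generate the tertiary C4 radical, which closes ring A and then ring B (C10 onto C9). The β-silyl radical at C8 is oxidised and desilylated to the C8=C17 methylene, which should give (1R,2S,5R)-5-methyl-2-(2-phenylpropan-2-yl)cyclohexyl 15-(tert-butyldiphenylsilyloxy)-3-oxolabda-8(17),13E-dien-19-oate F6 with the axial ester. The auxiliary is expected to shield one face of the radical; its antipode would be used should the sense of induction be the opposite one. LiAlH4 reduces the ketone and the hindered ester to 15-(tert-butyldiphenylsilyloxy)labda-8(17),13E-diene-3β,19-diol F7, and t-BuMe2SiCl with imidazole silylates only the primary hydroxyl to return to 27.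

Step 16. What may go wrong: poor facial selectivity of hydride delivery, because the axial 4β-silyloxymethyl group may screen the β-face enough for the bulky hydride to attack axially and return the equatorial 3β-alcohol. The fallback replaces steric control by intramolecular, hydroxyl-directed delivery, sets out from 28 and comes back at 29. Acid methanolysis of 28 (camphorsulfonic acid, MeOH) frees the C19 hydroxyl and gives 15-(tert-butyldiphenylsilyloxy)-19-hydroxylabda-8(17),13E-dien-3-one F8. Me4NBH(OAc)3 in MeCN/AcOH (Evans–Saksena reduction) binds the C19 oxygen and delivers hydride to the β-face of C3, which should give 15-(tert-butyldiphenylsilyloxy)labda-8(17),13E-diene-3α,19-diol F9. t-BuMe2SiCl with imidazole then silylates only the primary hydroxyl and returns to 29.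

Step 18. What may go wrong: poor discrimination between the two silyl ethers, because the neopentyl, axial C19 silyl ether is shielded and its acidolysis may be slow enough for loss of the allylic silyl ether or migration of the exocyclic alkene to compete. The fallback differentiates the two hydroxyls by the steric demand of re-silylation instead of by the rate of cleavage, sets out from 31 and comes back at 32. Bu4NF removes both silyl groups of 31 and gives 3α-acetoxylabda-8(17),13E-diene-15,19-diol F10. One equivalent of t-BuPh2SiCl with imidazole at 0 °C then re-silylates only the unhindered allylic C15 hydroxyl and returns to 32.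

Further compounds
F1 | step 14 | ethyl (2E,6Z,10E)-12-(tert-butyldiphenylsilyloxy)-2,10-dimethyl-6-[(trimethylsilyl)methyl]dodeca-2,6,10-trienoate | CCOC(=O)/C(C)=C/CC/C(C[Si](C)(C)C)=C/CC/C(C)=C/CO[Si](c1ccccc1)(c1ccccc1)C(C)(C)C
F2 | step 14 | (2E,6Z,10E)-12-(tert-butyldiphenylsilyloxy)-2,10-dimethyl-6-[(trimethylsilyl)methyl]dodeca-2,6,10-trien-1-ol | OC/C(C)=C/CC/C(C[Si](C)(C)C)=C/CC/C(C)=C/CO[Si](c1ccccc1)(c1ccccc1)C(C)(C)C
F3 | step 14 | tert-butyl{[(2E,6Z,10E)-12-bromo-3,11-dimethyl-7-[(trimethylsilyl)methyl]dodeca-2,6,10-trien-1-yl]oxy}diphenylsilane | BrC/C(C)=C/CC/C(C[Si](C)(C)C)=C/CC/C(C)=C/CO[Si](c1ccccc1)(c1ccccc1)C(C)(C)C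
F4 | step 14 | (1R,2S,5R)-5-methyl-2-(2-phenylpropan-2-yl)cyclohexyl 2-methyl-3-oxobutanoate | CC(C)(c1ccccc1)[C@@H]1CC[C@@H](C)C[C@H]1OC(=O)C(C)C(C)=O
F5 | step 14 | (1R,2S,5R)-5-methyl-2-(2-phenylpropan-2-yl)cyclohexyl (6E,10Z,14E)-16-(tert-butyldiphenylsilyloxy)-2,6,14-trimethyl-3-oxo-10-[(trimethylsilyl)methyl]hexadeca-6,10,14-trienoate | CC(C)(c1ccccc1)[C@@H]1CC[C@@H](C)C[C@H]1OC(=O)C(C)C(=O)CC/C(C)=C/CC/C(C[Si](C)(C)C)=C/CC/C(C)=C/CO[Si](c1ccccc1)(c1ccccc1)C(C)(C)C
F6 | step 14 | (1R,2S,5R)-5-methyl-2-(2-phenylpropan-2-yl)cyclohexyl 15-(tert-butyldiphenylsilyloxy)-3-oxolabda-8(17),13E-dien-19-oate | C=C1CC[C@@H]2[C@](C)(CCC(=O)[C@]2(C)C(=O)O[C@@H]3C[C@H](C)CC[C@H]3C(C)(C)c3ccccc3)[C@H]1CC/C(C)=C/CO[Si](c1ccccc1)(c1ccccc1)C(C)(C)C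
F7 | step 14 | 15-(tert-butyldiphenylsilyloxy)labda-8(17),13E-diene-3β,19-diol | C=C1CC[C@@H]2[C@](C)(CC[C@H](O)[C@]2(C)CO)[C@H]1CC/C(C)=C/CO[Si](c1ccccc1)(c1ccccc1)C(C)(C)C
F8 | step 16 | 15-(tert-butyldiphenylsilyloxy)-19-hydroxylabda-8(17),13E-dien-3-one | C=C1CC[C@@H]2[C@](C)(CCC(=O)[C@]2(C)CO)[C@H]1CC/C(C)=C/CO[Si](c1ccccc1)(c1ccccc1)C(C)(C)C
F9 | step 16 | 15-(tert-butyldiphenylsilyloxy)labda-8(17),13E-diene-3α,19-diol | C=C1CC[C@@H]2[C@](C)(CC[C@@H](O)[C@]2(C)CO)[C@H]1CC/C(C)=C/CO[Si](c1ccccc1)(c1ccccc1)C(C)(C)C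
F10 | step 18 | 3α-acetoxylabda-8(17),13E-diene-15,19-diol | C=C1CC[C@@H]2[C@](C)(CC[C@@H](OC(C)=O)[C@]2(C)CO)[C@H]1CC/C(C)=C/CO
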